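**Plan** (naphthalene numbering of the core: C1 CH–CHO, C2 =C–CHO, C3, C4, C4a, C5/C6 methyl-bearing alkene, C7, C8 O-acyl, C8a angular methyl)
1. Retrosynthesis: cut the C8 ester, take the dialdehyde back to a C1/C2 diester, then cut ring B at C3–C4 and C1–C8a, giving a ring A bromomethyl enone and the dianion of methyl acetoacetate.
2. Enabling feature: C4 and C8a are 1,3 across C4a, and C3 and C1 are 1,3 across C2. A temporary ketone at C5 makes C4 (allylic CH2Br) and C8a (enone β-carbon) a 1,3-dielectrophile; a temporary ketone at C2 makes C3/C1 the γ/α carbons of a 1,3-dinucleophile.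
3. Forward: ring A from a phenol (oxidative dearomatisation, conjugate methylation, CBS reduction); ring B by one-pot γ-alkylation/intramolecular Michael addition; then the C5 ketone becomes the C5 methyl alkene and the C2 ketone the C2 ester (both via enol triflates); deconjugation, reduction, acylation, Swern oxidation.
4. Stereochemistry: C8 by CBS reduction; C8a by Michael addition anti to the C8 silyloxy group; C4a by equilibration next to the C5 ketone (trans fusion); C1 by kinetic protonation of a dienolate, secured as the O8→C1 lactone; Z alkene by Lindlar reduction.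

Key step: step 7

Assumption: 3-(hydroxymethyl)-2-methylphenol (1) is taken as a catalogue compound. The C6 methyl stereocentre of 4–11 is temporary and is erased in step 8.

Step 1
Reactants: 1 3-(hydroxymethyl)-2-methylphenol
Product: 3 3-(hydroxymethyl)-4,4-dimethoxy-2-methylcyclohexa-2,5-dien-1-one, via 4-methoxyphenol intermediate 2 (not isolated)
Conditions: PhI(OAc)2 (2.2 equiv), MeOH, 0 °C → rt
Reagents that add atoms: methanol (CO)
Why: Hypervalent-iodine oxidative dearomatisation of a para-unsubstituted phenol in methanol (two successive two-electron oxidations with para capture by methanol) should give the para-quinone monoketal; no stereocentre is formed.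

Step 2
Reactants: 3 3-(hydroxymethyl)-4,4-dimethoxy-2-methylcyclohexa-2,5-dien-1-one
Product: 4 (5S)-3-(hydroxymethyl)-4,4-dimethoxy-2,5-dimethylcyclohex-2-en-1-one
Conditions: Me2Zn (2.5 equiv), Cu(OTf)2 (2 mol %), BINOL-derived phosphoramidite (4 mol %, enantiomer selected for the 5S product), toluene, −25 °C; aq. NH4Cl
Reagents that add atoms: dimethylzinc (C[Zn]C)
Why: Copper-catalysed enantioselective conjugate addition of a dialkylzinc to a quinone monoketal should occur only at the unsubstituted enone arm (the other β-carbon is fully substituted), the ligand setting the temporary C5 stereocentre.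

Step 3
Reactants: 4 (5S)-3-(hydroxymethyl)-4,4-dimethoxy-2,5-dimethylcyclohex-2-en-1-one
Product: 5 (1R,5S)-3-(hydroxymethyl)-4,4-dimethoxy-2,5-dimethylcyclohex-2-en-1-ol
Conditions: (S)-2-methyl-CBS-oxazaborolidine (10 mol %), BH3·SMe2, THF, −20 °C; MeOH quench
Reagents that add atoms: none
Why: Corey–Bakshi–Shibata 1,2-reduction of the 2-methyl enone, with the alkenyl side as the large group, should give the (1R) allylic alcohol under reagent control (this carbon becomes C8 of the target).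

Step 4
Reactants: 5 (1R,5S)-3-(hydroxymethyl)-4,4-dimethoxy-2,5-dimethylcyclohex-2-en-1-ol
Product: 6 bis(tert-butyldimethylsilyl) ether of 5
Conditions: t-BuMe2SiCl (2.5 equiv), imidazole, DMAP (cat.), DMF, rt → 40 °C
Reagents that add atoms: tert-butylchlorodimethylsilane (CC(C)(C)[Si](C)(C)Cl)
Why: Standard silylation of both hydroxyls under non-acidic conditions protects the allylic ketal and gives the bulky C8 silyl ether that later directs the Michael addition.

Step 5
Reactants: 6 bis(tert-butyldimethylsilyl) ether of 5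
Product: 7 (4R,6S)-4-{[tert-butyl(dimethyl)silyl]oxy}-2-(hydroxymethyl)-3,6-dimethylcyclohex-2-en-1-one
Conditions: 1 M aq. HCl, THF, 0 °C → rt
Reagents that add atoms: water (O)
Why: Aqueous acid should hydrolyse the dimethyl ketal to the enone and cleave the primary allylic silyl ether faster than the hindered secondary one; C6 becomes epimerisable but is erased in step 8.

Step 6
Reactants: 7 (4R,6S)-4-{[tert-butyl(dimethyl)silyl]oxy}-2-(hydroxymethyl)-3,6-dimethylcyclohex-2-en-1-one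
Product: 8 (4R,6S)-2-(bromomethyl)-4-{[tert-butyl(dimethyl)silyl]oxy}-3,6-dimethylcyclohex-2-en-1-one
Conditions: CBr4, PPh3, CH2Cl2, 0 °C
Reagents that add atoms: tetrabromomethane (BrC(Br)(Br)Br)
Why: Appel bromination of the primary allylic alcohol gives the 2-(bromomethyl) enone under neutral conditions that leave the γ-silyloxy enone intact.

Step 7
Reactants: 8 (4R,6S)-2-(bromomethyl)-4-{[tert-butyl(dimethyl)silyl]oxy}-3,6-dimethylcyclohex-2-en-1-one; 9 methyl acetoacetate
Product: 11 methyl (4aR,6S,8R,8aS)-8-{[tert-butyl(dimethyl)silyl]oxy}-2-hydroxy-6,8a-dimethyl-5-oxo-3,4,4a,5,6,7,8,8a-octahydronaphthalene-1-carboxylate (enol form of the β-keto ester), via alkylated keto ester 10 (not isolated)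
Conditions: 9, NaH then n-BuLi, THF, 0 °C; 8, −78 → 0 °C; then MeOH, 0 → 40 °C; aq. NH4Cl
Reagents that add atoms: none
Why: The Weiler dianion of 9 is alkylated at its γ-carbon by the primary allylic bromide (SN2), forming C3–C4 and leaving the enolate of 10; after methanol is added this β-keto ester enolate adds to the enone β-carbon C8a (intramolecular Michael addition), forming C1–C8a and the quaternary centre. The closest known reaction types are dianion γ-alkylation followed by Michael cyclisation, together a Robinson-type [3+3] annulation. Ring B closes in a 6-(enolendo)-endo-trig mode. At C8a the nucleophile should add anti to the C8 silyloxy group, which A1,2 strain with the C8a methyl holds pseudoaxial, so the methyl ends cis to O8; C4a is protonated and equilibrated next to the C5 ketone to the trans-fused isomer (as in 5α-4-oxo steroids); C6 settles equatorial; C1 remains an enol and is set in step 11. The step needs γ- over α-alkylation (secured by the dianion), SN2 over SN2′ (primary bromide versus fully substituted C8a), and C- over O-cyclisation (the oxa-Michael adduct is reversible under methoxide, the C–C adduct is not).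

Step 8
Reactants: 11 methyl (4aR,6S,8R,8aS)-8-{[tert-butyl(dimethyl)silyl]oxy}-2-hydroxy-6,8a-dimethyl-5-oxo-3,4,4a,5,6,7,8,8a-octahydronaphthalene-1-carboxylate
Product: 12 methyl (4aR,8R,8aS)-8-{[tert-butyl(dimethyl)silyl]oxy}-6,8a-dimethyl-2,5-bis{[(trifluoromethyl)sulfonyl]oxy}-3,4,4a,7,8,8a-hexahydronaphthalene-1-carboxylate
Conditions: KN(SiMe3)2 (2.3 equiv), THF, −78 °C; PhNTf2 (2.5 equiv), −78 °C → rt
Reagents that add atoms: N-phenylbis(trifluoromethanesulfonimide) (O=S(=O)(N(c1ccccc1)S(=O)(=O)C(F)(F)F)C(F)(F)F)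
Why: Two equivalents of base give the β-keto ester enolate and the C5 ketone enolate on the C6 side (away from the hindered ring-fusion methine), and O-triflation of both (enol triflate formation) removes the temporary C6 stereocentre.

Step 9
Reactants: 12 methyl (4aR,8R,8aS)-8-{[tert-butyl(dimethyl)silyl]oxy}-6,8a-dimethyl-2,5-bis{[(trifluoromethyl)sulfonyl]oxy}-3,4,4a,7,8,8a-hexahydronaphthalene-1-carboxylate
Product: 13 dimethyl (4aR,8R,8aS)-8-{[tert-butyl(dimethyl)silyl]oxy}-6,8a-dimethyl-5-{[(trifluoromethyl)sulfonyl]oxy}-3,4,4a,7,8,8a-hexahydronaphthalene-1,2-dicarboxylate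
Conditions: CO (1 atm), MeOH, Pd(OAc)2 (5 mol %), dppp (5 mol %), Et3N, DMF, 40 °C
Reagents that add atoms: carbon monoxide ([C-]#[O+]); methanol (CO)
Why: Palladium-catalysed methoxycarbonylation of an enol triflate should take place at the electron-poor β-(triflyloxy)enoate, which undergoes oxidative addition much faster than the hindered unactivated C5 triflate.

Step 10
Reactants: 13 dimethyl (4aR,8R,8aS)-8-{[tert-butyl(dimethyl)silyl]oxy}-6,8a-dimethyl-5-{[(trifluoromethyl)sulfonyl]oxy}-3,4,4a,7,8,8a-hexahydronaphthalene-1,2-dicarboxylate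
Product: 14 dimethyl (4aS,8R,8aS)-8-{[tert-butyl(dimethyl)silyl]oxy}-5,6,8a-trimethyl-3,4,4a,7,8,8a-hexahydronaphthalene-1,2-dicarboxylate
Conditions: MeZnCl (3 equiv), PdCl2(dppf) (5 mol %), THF, 60 °C
Reagents that add atoms: methylzinc chloride (C[Zn]Cl)
Why: Negishi coupling of the remaining alkenyl triflate installs the C5 methyl and so fixes the tetrasubstituted C5=C6 alkene; the esters tolerate the organozinc.

Step 11
Reactants: 14 dimethyl (4aS,8R,8aS)-8-{[tert-butyl(dimethyl)silyl]oxy}-5,6,8a-trimethyl-3,4,4a,7,8,8a-hexahydronaphthalene-1,2-dicarboxylate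
Product: 15 dimethyl (1R,4aS,8R,8aS)-8-{[tert-butyl(dimethyl)silyl]oxy}-5,6,8a-trimethyl-1,4,4a,7,8,8a-hexahydronaphthalene-1,2-dicarboxylate
Conditions: LiN(i-Pr)2 (1.2 equiv), HMPA, THF, −78 °C; then AcOH, −78 °C
Reagents that add atoms: none
Why: Deconjugative protonation: the amide removes H3 (γ to the C1 ester) and the dienolate is protonated kinetically at C1 from the α face, anti to the axial C8a methyl, giving 1α-H and the C2=C3 enoate.

Step 12
Reactants: 15 dimethyl (1R,4aS,8R,8aS)-8-{[tert-butyl(dimethyl)silyl]oxy}-5,6,8a-trimethyl-1,4,4a,7,8,8a-hexahydronaphthalene-1,2-dicarboxylate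
Product: 17 γ-lactone closed between O8 and the C1 carbonyl (methyl ester at C2 retained; 1R,4aS,8R,8aS), via hydroxy diester 16 (not isolated)
Conditions: Bu4NF (1.2 equiv), THF, 0 °C → rt; aq. NH4Cl
Reagents that add atoms: none
Why: Fluoride desilylation frees the 8β-alkoxide, which lies syn-parallel to the 1β-ester across C8a and should lactonise; only the desired C1 epimer can close this ring, so any epimerisation at C1 is corrected.

Step 13
Reactants: 17 γ-lactone closed between O8 and the C1 carbonyl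
Product: 18 (1S,4aS,8R,8aS)-1,2-bis(hydroxymethyl)-5,6,8a-trimethyl-1,4,4a,7,8,8a-hexahydronaphthalen-8-ol
Conditions: LiAlH4, THF, 0 °C; Rochelle-salt work-up
Reagents that add atoms: none
Why: Hydride reduction of the lactone and of the conjugated ester (1,2-mode) gives the triol without touching a stereocentre (the C1 descriptor changes only by priority).

Step 14
Reactants: 18 (1S,4aS,8R,8aS)-1,2-bis(hydroxymethyl)-5,6,8a-trimethyl-1,4,4a,7,8,8a-hexahydronaphthalen-8-ol
Product: 19 (1S,4aS,8R,8aS)-5,6,8a-trimethyl-1,2-bis{[(triethylsilyl)oxy]methyl}-1,4,4a,7,8,8a-hexahydronaphthalen-8-ol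
Conditions: Et3SiCl (2.1 equiv), imidazole, CH2Cl2, −40 → 0 °C
Reagents that add atoms: chlorotriethylsilane (CC[Si](Cl)(CC)CC)
Why: The two primary hydroxyls should be silylated selectively over the secondary C8 hydroxyl, which sits next to the quaternary carbon.

Step 15
Reactants: 19 (1S,4aS,8R,8aS)-5,6,8a-trimethyl-1,2-bis{[(triethylsilyl)oxy]methyl}-1,4,4a,7,8,8a-hexahydronaphthalen-8-ol; 20 3-phenylprop-2-ynoic acid
Product: 21 (1S,4aS,8R,8aS)-5,6,8a-trimethyl-1,2-bis{[(triethylsilyl)oxy]methyl}-1,4,4a,7,8,8a-hexahydronaphthalen-8-yl 3-phenylprop-2-ynoate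
Conditions: DCC, DMAP (cat.), CH2Cl2, 0 °C → rt
Reagents that add atoms: none
Why: Steglich esterification with the slim alkynoic acid acylates the hindered alcohol and avoids the Z to E isomerisation that a Z-cinnamoyl donor could suffer under acyl-transfer catalysis.

Step 16
Reactants: 21 (1S,4aS,8R,8aS)-5,6,8a-trimethyl-1,2-bis{[(triethylsilyl)oxy]methyl}-1,4,4a,7,8,8a-hexahydronaphthalen-8-yl 3-phenylprop-2-ynoate
Product: 22 (1S,4aS,8R,8aS)-5,6,8a-trimethyl-1,2-bis{[(triethylsilyl)oxy]methyl}-1,4,4a,7,8,8a-hexahydronaphthalen-8-yl (2Z)-3-phenylprop-2-enoate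
Conditions: H2 (1 atm), Pd/CaCO3 poisoned with Pb(OAc)2, quinoline, EtOAc, rt
Reagents that add atoms: none
Why: Lindlar semi-hydrogenation adds hydrogen syn to the alkyne to give the Z-cinnamate, leaving the trisubstituted and tetrasubstituted ring alkenes untouched.

Step 17
Reactants: 22 (1S,4aS,8R,8aS)-5,6,8a-trimethyl-1,2-bis{[(triethylsilyl)oxy]methyl}-1,4,4a,7,8,8a-hexahydronaphthalen-8-yl (2Z)-3-phenylprop-2-enoate
Product: 23 (1S,4aS,8R,8aS)-1,2-bis(hydroxymethyl)-5,6,8a-trimethyl-1,4,4a,7,8,8a-hexahydronaphthalen-8-yl (2Z)-3-phenylprop-2-enoate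
Conditions: HF·pyridine, pyridine, THF, 0 °C
Reagents that add atoms: none
Why: Buffered fluoride cleaves the triethylsilyl ethers under mildly acidic conditions, under which neither acyl migration nor alkene isomerisation is expected.

Step 18
Reactants: 23 (1S,4aS,8R,8aS)-1,2-bis(hydroxymethyl)-5,6,8a-trimethyl-1,4,4a,7,8,8a-hexahydronaphthalen-8-yl (2Z)-3-phenylprop-2-enoate
Product: 24 (1R,4aS,8R,8aS)-1,2-diformyl-5,6,8a-trimethyl-1,4,4a,7,8,8a-hexahydronaphthalen-8-yl (2Z)-3-phenylprop-2-enoate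
Conditions: (COCl)2, DMSO, CH2Cl2, −78 °C; then i-Pr2NEt, −78 → −40 °C
Reagents that add atoms: none
Why: Swern oxidation activates both primary alcohols before either aldehyde is released, which avoids lactol and lactone formation in the ene-1,4-diol, and the hindered amine at low temperature should spare the epimerisable C1 centre.

**Compound list**
1 | 3-(hydroxymethyl)-2-methylphenol | Cc1c(O)cccc1CO | starting material
2 | 3-(hydroxymethyl)-4-methoxy-2-methylphenol | COc1ccc(O)c(C)c1CO | intermediate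
3 | 3-(hydroxymethyl)-4,4-dimethoxy-2-methylcyclohexa-2,5-dien-1-one | CC1=C(CO)C(OC)(OC)C=CC1=O | intermediate
4 | (5S)-3-(hydroxymethyl)-4,4-dimethoxy-2,5-dimethylcyclohex-2-en-1-one | CC1=C(CO)C(OC)(OC)[C@@H](C)CC1=O | intermediate
5 | (1R,5S)-3-(hydroxymethyl)-4,4-dimethoxy-2,5-dimethylcyclohex-2-en-1-ol | CC1=C(CO)C(OC)(OC)[C@@H](C)C[C@H]1O | intermediate
6 | bis(tert-butyldimethylsilyl) ether of 5 (1R,5S) | CC1=C(CO[Si](C)(C)C(C)(C)C)C(OC)(OC)[C@@H](C)C[C@H]1O[Si](C)(C)C(C)(C)C | intermediate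
7 | (4R,6S)-4-{[tert-butyl(dimethyl)silyl]oxy}-2-(hydroxymethyl)-3,6-dimethylcyclohex-2-en-1-one | CC1=C(CO)C(=O)[C@@H](C)C[C@H]1O[Si](C)(C)C(C)(C)C | intermediate
8 | (4R,6S)-2-(bromomethyl)-4-{[tert-butyl(dimethyl)silyl]oxy}-3,6-dimethylcyclohex-2-en-1-one | CC1=C(CBr)C(=O)[C@@H](C)C[C@H]1O[Si](C)(C)C(C)(C)C | intermediate
9 | methyl acetoacetate (methyl 3-oxobutanoate) | CC(=O)CC(=O)OC | starting material
10 | methyl 5-[(3R,5S)-3-{[tert-butyl(dimethyl)silyl]oxy}-2,5-dimethyl-6-oxocyclohex-1-en-1-yl]-3-oxopentanoate | CC1=C(CCC(=O)CC(=O)OC)C(=O)[C@@H](C)C[C@H]1O[Si](C)(C)C(C)(C)C | intermediate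
11 | methyl (4aR,6S,8R,8aS)-8-{[tert-butyl(dimethyl)silyl]oxy}-2-hydroxy-6,8a-dimethyl-5-oxo-3,4,4a,5,6,7,8,8a-octahydronaphthalene-1-carboxylate (enol form; trans-fused, 6-Me, 8-OSi and 8a-Me all cis) | C[C@@H]1C(=O)[C@@H]2CCC(O)=C(C(=O)OC)[C@@]2(C)[C@H](O[Si](C)(C)C(C)(C)C)C1 | intermediate
12 | methyl (4aR,8R,8aS)-8-{[tert-butyl(dimethyl)silyl]oxy}-6,8a-dimethyl-2,5-bis{[(trifluoromethyl)sulfonyl]oxy}-3,4,4a,7,8,8a-hexahydronaphthalene-1-carboxylate | CC1=C(OS(=O)(=O)C(F)(F)F)[C@@H]2CCC(OS(=O)(=O)C(F)(F)F)=C(C(=O)OC)[C@@]2(C)[C@H](O[Si](C)(C)C(C)(C)C)C1 | intermediate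
13 | dimethyl (4aR,8R,8aS)-8-{[tert-butyl(dimethyl)silyl]oxy}-6,8a-dimethyl-5-{[(trifluoromethyl)sulfonyl]oxy}-3,4,4a,7,8,8a-hexahydronaphthalene-1,2-dicarboxylate | CC1=C(OS(=O)(=O)C(F)(F)F)[C@@H]2CCC(C(=O)OC)=C(C(=O)OC)[C@@]2(C)[C@H](O[Si](C)(C)C(C)(C)C)C1 | intermediate
14 | dimethyl (4aS,8R,8aS)-8-{[tert-butyl(dimethyl)silyl]oxy}-5,6,8a-trimethyl-3,4,4a,7,8,8a-hexahydronaphthalene-1,2-dicarboxylate | CC1=C(C)[C@@H]2CCC(C(=O)OC)=C(C(=O)OC)[C@@]2(C)[C@H](O[Si](C)(C)C(C)(C)C)C1 | intermediate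
15 | dimethyl (1R,4aS,8R,8aS)-8-{[tert-butyl(dimethyl)silyl]oxy}-5,6,8a-trimethyl-1,4,4a,7,8,8a-hexahydronaphthalene-1,2-dicarboxylate | CC1=C(C)[C@@H]2CC=C(C(=O)OC)[C@H](C(=O)OC)[C@@]2(C)[C@H](O[Si](C)(C)C(C)(C)C)C1 | intermediate
16 | dimethyl (1R,4aS,8R,8aS)-8-hydroxy-5,6,8a-trimethyl-1,4,4a,7,8,8a-hexahydronaphthalene-1,2-dicarboxylate | CC1=C(C)[C@@H]2CC=C(C(=O)OC)[C@H](C(=O)OC)[C@@]2(C)[C@H](O)C1 | intermediate
17 | γ-lactone of 16 closed between O8 and the C1 carbonyl, methyl ester at C2 retained (1R,4aS,8R,8aS) | CC1=C(C)[C@@H]2CC=C(C(=O)OC)[C@@H]3C(=O)O[C@H](C1)[C@@]23C | intermediate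
18 | (1S,4aS,8R,8aS)-1,2-bis(hydroxymethyl)-5,6,8a-trimethyl-1,4,4a,7,8,8a-hexahydronaphthalen-8-ol | CC1=C(C)[C@@H]2CC=C(CO)[C@H](CO)[C@@]2(C)[C@H](O)C1 | intermediate
19 | (1S,4aS,8R,8aS)-5,6,8a-trimethyl-1,2-bis{[(triethylsilyl)oxy]methyl}-1,4,4a,7,8,8a-hexahydronaphthalen-8-ol | CC1=C(C)[C@@H]2CC=C(CO[Si](CC)(CC)CC)[C@H](CO[Si](CC)(CC)CC)[C@@]2(C)[C@H](O)C1 | intermediate
20 | 3-phenylprop-2-ynoic acid (phenylpropiolic acid) | OC(=O)C#Cc1ccccc1 | starting material
21 | (1S,4aS,8R,8aS)-5,6,8a-trimethyl-1,2-bis{[(triethylsilyl)oxy]methyl}-1,4,4a,7,8,8a-hexahydronaphthalen-8-yl 3-phenylprop-2-ynoate | CC1=C(C)[C@@H]2CC=C(CO[Si](CC)(CC)CC)[C@H](CO[Si](CC)(CC)CC)[C@@]2(C)[C@H](OC(=O)C#Cc2ccccc2)C1 | intermediate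
22 | (1S,4aS,8R,8aS)-5,6,8a-trimethyl-1,2-bis{[(triethylsilyl)oxy]methyl}-1,4,4a,7,8,8a-hexahydronaphthalen-8-yl (2Z)-3-phenylprop-2-enoate | CC1=C(C)[C@@H]2CC=C(CO[Si](CC)(CC)CC)[C@H](CO[Si](CC)(CC)CC)[C@@]2(C)[C@H](OC(=O)/C=C\c2ccccc2)C1 | intermediate
23 | (1S,4aS,8R,8aS)-1,2-bis(hydroxymethyl)-5,6,8a-trimethyl-1,4,4a,7,8,8a-hexahydronaphthalen-8-yl (2Z)-3-phenylprop-2-enoate | CC1=C(C)[C@@H]2CC=C(CO)[C@H](CO)[C@@]2(C)[C@H](OC(=O)/C=C\c2ccccc2)C1 | intermediate
24 | (1R,4aS,8R,8aS)-1,2-diformyl-5,6,8a-trimethyl-1,4,4a,7,8,8a-hexahydronaphthalen-8-yl (2Z)-3-phenylprop-2-enoate | CC1=C(C)[C@@H]2CC=C(C=O)[C@H](C=O)[C@@]2(C)[C@H](OC(=O)/C=C\c2ccccc2)C1 | target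

Total step count: 18. Longest linear sequence: 18 steps (from 1).

**Steps most likely to fail**

Step 7. The keto ester enolate may close through oxygen instead of carbon (oxa-Michael), or the ring fusion may not equilibrate to trans. Fallback: the cascade is split and the ring closed under Lewis acid instead of base. The alkylation is quenched at −78 °C with AcOH to isolate 10. Its β-keto ester is silylated (Me3SiCl, Et3N, DMF) to methyl (2Z)-5-[(3R,5S)-3-{[tert-butyl(dimethyl)silyl]oxy}-2,5-dimethyl-6-oxocyclohex-1-en-1-yl]-3-[(trimethylsilyl)oxy]pent-2-enoate F1. F1 is cyclised with TiCl4 in CH2Cl2 at −78 °C (intramolecular Mukaiyama–Michael addition, carbon-selective and irreversible). Aqueous work-up and a short NaOMe/MeOH equilibration of C4a return the route to 11.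

Step 9. Oxidative addition may fail to discriminate between the two enol triflates. Fallback: the two carbonyls are handled one after the other. Starting from 11, NaH (1 equiv) and PhNTf2 triflate only the β-keto ester, giving methyl (4aR,6S,8R,8aS)-8-{[tert-butyl(dimethyl)silyl]oxy}-6,8a-dimethyl-5-oxo-2-{[(trifluoromethyl)sulfonyl]oxy}-3,4,4a,5,6,7,8,8a-octahydronaphthalene-1-carboxylate F2. Methoxycarbonylation (Pd(OAc)2, dppp, CO, MeOH, Et3N) gives dimethyl (4aR,6S,8R,8aS)-8-{[tert-butyl(dimethyl)silyl]oxy}-6,8a-dimethyl-5-oxo-3,4,4a,5,6,7,8,8a-octahydronaphthalene-1,2-dicarboxylate F3. Kinetic enolisation of the C5 ketone (KN(SiMe3)2, −78 °C) and PhNTf2 then return the route to 13.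

Step 11. Protonation of the dienolate may show poor facial selectivity, or the amide base may attack the crowded ene diester. Fallback: the deconjugation is run under thermodynamic control with the lactone as a temporary ring. Starting from 14, Bu4NF gives dimethyl (4aS,8R,8aS)-8-hydroxy-5,6,8a-trimethyl-3,4,4a,7,8,8a-hexahydronaphthalene-1,2-dicarboxylate F4, which should close to the alkylidene γ-lactone between O8 and the C1 carbonyl F5. DBU in toluene at 60 °C then moves the double bond to C2=C3; the lactone ring allows only the 1α-H configuration. The route is rejoined at 17.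

Further compounds
F1 | step 7 | methyl (2Z)-5-[(3R,5S)-3-{[tert-butyl(dimethyl)silyl]oxy}-2,5-dimethyl-6-oxocyclohex-1-en-1-yl]-3-[(trimethylsilyl)oxy]pent-2-enoate | CC1=C(CC/C(O[Si](C)(C)C)=C/C(=O)OC)C(=O)[C@@H](C)C[C@H]1O[Si](C)(C)C(C)(C)C
F2 | step 9 | methyl (4aR,6S,8R,8aS)-8-{[tert-butyl(dimethyl)silyl]oxy}-6,8a-dimethyl-5-oxo-2-{[(trifluoromethyl)sulfonyl]oxy}-3,4,4a,5,6,7,8,8a-octahydronaphthalene-1-carboxylate | C[C@@H]1C(=O)[C@@H]2CCC(OS(=O)(=O)C(F)(F)F)=C(C(=O)OC)[C@@]2(C)[C@H](O[Si](C)(C)C(C)(C)C)C1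
F3 | step 9 | dimethyl (4aR,6S,8R,8aS)-8-{[tert-butyl(dimethyl)silyl]oxy}-6,8a-dimethyl-5-oxo-3,4,4a,5,6,7,8,8a-octahydronaphthalene-1,2-dicarboxylate | C[C@@H]1C(=O)[C@@H]2CCC(C(=O)OC)=C(C(=O)OC)[C@@]2(C)[C@H](O[Si](C)(C)C(C)(C)C)C1
F4 | step 11 | dimethyl (4aS,8R,8aS)-8-hydroxy-5,6,8a-trimethyl-3,4,4a,7,8,8a-hexahydronaphthalene-1,2-dicarboxylate | CC1=C(C)[C@@H]2CCC(C(=O)OC)=C(C(=O)OC)[C@@]2(C)[C@H](O)C1
F5 | step 11 | alkylidene γ-lactone of F4 closed between O8 and the C1 carbonyl (C1=C2 retained, methyl ester at C2) | CC1=C(C)[C@@H]2CCC(C(=O)OC)=C3C(=O)O[C@H](C1)[C@@]23C
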